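**Retrosynthetic overview**
1. Ring carbons are numbered C1–C13 along the SMILES (C1 octyl, C5 tertiary OH, C6 CO2H, C8 secondary OH). Rings: A = cyclobutane C1-C2-C12-C11, B = cyclopentane C9-C10-C11-C12-C13, C = C2-C3-C4-C5-C13-C12, D = C5-C6-C7-C8-C9-C13. The strategy rests on the A/B bicyclo[3.2.0]heptane: its bonds C11–C12 and C1–C2 connect what can be a ring-C alkene (C2=C12) and a chain alkene (C11=C1) held three atoms apart (C13, C9, C10).
2. Retro-[2+2] across C11–C12 and C1–C2 leads from tricyclic ketone 22 to the 4-substituted cyclohex-2-enone 21, which carries an E-alkenyl arm.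
3. Ring D is cut at C5–C6 (thiolate Michael–aldol of a Z-enoate onto a C5 ketone, then elimination) and at C7–C8 (propiolate plus C8 aldehyde, C8 set by Midland reduction). C5=O and C3=C4 come from the C3 ketone by Saegusa–Ito oxidation, epoxidation and Wharton transposition.
4. In 21, C13 comes by Johnson–Claisen relay from the allylic C2 carbinol of the 1,2-dioxygenated cyclohexene 6; only this pattern puts carbon on C13 and leaves C3–O allylic for the enone. C9 is set by Evans allylation, because silyl ketene acetals of cyclohexenyl esters divide between chair and boat and their preferred paths lead to the 9-epimer.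
5. Order of rings: C (bought) → B and A together (step 13) → D (step 25).

Key step: step 13

Assumption: (R)-cyclohex-2-en-1-ol (1) and (E)-undec-2-en-1-ol (14) are taken as catalogue compounds; the configurations drawn at transient centres (C4/C5 in 25–26, C5 in 27–28, C3/C6/C7 in 36–38) are the expected ones and are all erased later.

**Step 1**
Reactants: 1 (R)-cyclohex-2-en-1-ol
Product: 2 (1R,2R,6S)-7-oxabicyclo[4.1.0]heptan-2-ol (cis-2,3-epoxycyclohexanol)
Conditions: VO(acac)2 (cat.), t-BuOOH, CH2Cl2, 0 °C → rt
Reagents that add atoms: tert-butyl hydroperoxide, CC(C)(C)OO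
Why: Hydroxyl-directed vanadium-catalysed epoxidation of an allylic alcohol should deliver oxygen syn to the carbinol, so the bought centre (future C3) fixes the configuration of the future C2–O bond.

**Step 2**
Reactants: 2 cis-2,3-epoxycyclohexanol
Product: 3 TBS ether of 2
Conditions: TBSCl, imidazole, DMF, 0 °C → rt
Reagents that add atoms: tert-butyldimethylsilyl chloride, CC(C)(C)[Si](C)(C)Cl
Why: Imidazole-promoted silylation of a secondary alcohol touches no stereocentre, and its near-neutral medium avoids Payne migration of the epoxy alcohol.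

**Step 3**
Reactants: 3 TBS ether of cis-2,3-epoxycyclohexanol
Product: 6 (1S,6R)-6-(tert-butyldimethylsilyloxy)cyclohex-2-en-1-ol, via hydroxy selenide 4 (not isolated), via selenoxide 5 (not isolated)
Conditions: (PhSe)2, NaBH4, EtOH, rt → 50 °C; then THF, 30% H2O2, 0 °C → rt
Reagents that add atoms: none
Why: Epoxide-to-allylic-alcohol transposition by selenolate opening and selenoxide syn-elimination (Sharpless–Lauer reaction): the selenolate should attack trans-diaxially at the epoxide carbon remote from the silyloxy group (C12) and the selenoxide eliminates away from the carbinol carbon, which places the alkene at C12=C13 and leaves C2–O and C3–O untouched.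

**Step 4**
Reactants: 6 (1S,6R)-6-(tert-butyldimethylsilyloxy)cyclohex-2-en-1-ol; 7 triethyl orthoacetate
Product: 9 ethyl 2-[(1R,4R)-4-(tert-butyldimethylsilyloxy)cyclohex-2-en-1-yl]acetate, via ketene acetal 8 (not isolated)
Conditions: MeC(OEt)3 (solvent), EtCO2H (cat.), 140 °C, EtOH distilled off
Reagents that add atoms: triethyl orthoacetate (7), CCOC(C)(OCC)OCC
Why: Johnson–Claisen rearrangement: the [3,3] shift of 8 is suprafacial, so C13–C9 forms on the ring face that carried C2–O (sets C13), the alkene moves to C2=C12 and C3–O becomes allylic, and because C9 is still a CH2 group the chair/boat question has no stereochemical consequence.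

**Step 5**
Reactants: 9 ethyl ester
Product: 10 2-[(1R,4R)-4-(tert-butyldimethylsilyloxy)cyclohex-2-en-1-yl]acetic acid
Conditions: LiOH, THF/MeOH/H2O, rt; then 1 M HCl to pH 3
Reagents that add atoms: lithium hydroxide, [Li+].[OH-]
Why: Saponification of an unhindered ethyl ester, to which the silyl ether and the allylic centre C13 are inert.

**Step 6**
Reactants: 10 acid; 11 (S)-4-benzyl-1,3-oxazolidin-2-one
Product: 13 (4S)-4-benzyl-3-{2-[(1R,4R)-4-(tert-butyldimethylsilyloxy)cyclohex-2-en-1-yl]acetyl}-1,3-oxazolidin-2-one, via mixed anhydride 12 (not isolated)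
Conditions: PivCl, Et3N, THF, −20 °C; then 11/n-BuLi (THF, −78 °C), −78 → 0 °C
Reagents that add atoms: (S)-4-benzyl-1,3-oxazolidin-2-one (11), O=C1N[C@@H](Cc2ccccc2)CO1
Why: N-Acylation of the lithiated Evans oxazolidinone by the pivalic mixed anhydride takes place at the less hindered carbonyl and creates no stereocentre.

**Step 7**
Reactants: 14 (E)-undec-2-en-1-ol
Product: 15 (E)-1-bromoundec-2-ene
Conditions: CBr4, PPh3, CH2Cl2, 0 °C
Reagents that add atoms: carbon tetrabromide, BrC(Br)(Br)Br
Why: Appel bromination is an SN2 displacement at the primary allylic carbon under neutral conditions, so neither allylic transposition nor E/Z isomerisation is expected.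

**Step 8**
Reactants: 13 N-acyl oxazolidinone; 15 (E)-1-bromoundec-2-ene
Product: 17 (4S)-4-benzyl-3-{(2S,4E)-2-[(1S,4R)-4-(tert-butyldimethylsilyloxy)cyclohex-2-en-1-yl]tridec-4-enoyl}-1,3-oxazolidin-2-one, via sodium enolate 16 (not isolated)
Conditions: NaHMDS, THF, −78 °C; then 15, −78 → −40 °C
Reagents that add atoms: (E)-1-bromoundec-2-ene (15), CCCCCCCC/C=C/CBr
Why: Evans asymmetric alkylation: the benzyl group shields one face of the chelated Z-enolate 16, the allylic bromide is attacked (SN2) from the open face, and C9 should result S under auxiliary control whatever the bias of C13.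

**Step 9**
Reactants: 17 alkylated imide
Product: 18 (2S,4E)-2-[(1S,4R)-4-(tert-butyldimethylsilyloxy)cyclohex-2-en-1-yl]tridec-4-en-1-ol
Conditions: LiBH4, MeOH (1 equiv), Et2O, 0 °C
Reagents that add atoms: none
Why: Reductive cleavage of the N-acyl oxazolidinone with LiBH4 gives the primary alcohol without enolisation, so C9 is kept and the auxiliary is recovered.

**Step 10**
Reactants: 18 silyloxy alcohol
Product: 19 (1R,4S)-4-[(2S,4E)-1-hydroxytridec-4-en-2-yl]cyclohex-2-en-1-ol
Conditions: TBAF, THF, rt
Reagents that add atoms: none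
Why: Fluoride-induced cleavage of the silyl ether frees the C3 carbinol, and no other group responds to TBAF.

**Step 11**
Reactants: 19 diol
Product: 20 (1R,4S)-4-[(2S,4E)-1-(tert-butyldimethylsilyloxy)tridec-4-en-2-yl]cyclohex-2-en-1-ol
Conditions: TBSCl (1.05 equiv), imidazole, CH2Cl2, −10 °C
Reagents that add atoms: tert-butyldimethylsilyl chloride, CC(C)(C)[Si](C)(C)Cl
Why: Kinetically selective monosilylation, since the primary C8 hydroxyl reacts far faster with TBSCl than the secondary allylic C3 hydroxyl.

**Step 12**
Reactants: 20 allylic alcohol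
Product: 21 (4S)-4-[(2S,4E)-1-(tert-butyldimethylsilyloxy)tridec-4-en-2-yl]cyclohex-2-en-1-one
Conditions: DMP, pyridine, CH2Cl2, 0 °C → rt
Reagents that add atoms: none
Why: Dess–Martin oxidation gives the enone under buffered conditions that should neither deconjugate it nor epimerise the γ-centre C13, and the C3 stereocentre, its relay work done, is erased.

**Step 13**
Reactants: 21 4-substituted cyclohex-2-enone with E-alkenyl arm
Product: 22 tricyclic C3 ketone (rings A/B/C; H2, H11, H12, H13 all cis on the convex face, octyl exo on C1, CH2OTBS on C9 on the convex face trans to C5)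
Conditions: hν (366 nm, Pyrex), degassed MeCN (5 mM), 0 °C; then DBU (cat.), CH2Cl2, rt
Reagents that add atoms: none
Why: Excitation and intersystem crossing give the twisted triplet enone, whose β-carbon C12 attacks C11 in a 5-exo (1,5) closure that builds cyclopentane B, and after spin inversion the 1,4-biradical (α-acyl C2, secondary alkyl C1) couples C1–C2 in a 1,4-radical recombination that closes cyclobutane A. The closest known reaction type is the intramolecular enone–alkene [2+2] photocycloaddition of 4-(but-3-enyl)cyclohex-2-enones, which follows the rule of five and runs in the straight mode. C12 is set by C13, because the tether can reach only the enone face syn to C9 (cis B/C fusion), and C11 follows because only the biradical with C1 turned towards C2 can close while the other reverts to 21. C2 ends cis-fused, any trans A/C material being epimerised α to the C3 ketone by the DBU treatment. C1 is set in the last bond formation, where the rotating radical centre should place octyl on the convex face, trans to C10 and C3, the relationship that the E alkene also encodes. The step needs straight over crossed regiochemistry, secured by the three-atom spacer C13–C9–C10, and exo over endo closure at C1, secured by the bowl shape of the forming tricycle with the C9 arm pseudo-equatorial; the enone is the only chromophore that absorbs at this wavelength.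

**Step 14**
Reactants: 22 tricyclic C3 ketone
Product: 24 tricyclic C3 ketone with C4=C5 alkene (enone), via silyl enol ether 23 (not isolated)
Conditions: LDA, TMSCl, THF, −78 °C; then Pd(OAc)2 (1 equiv), MeCN, rt
Reagents that add atoms: none
Why: Saegusa–Ito oxidation: kinetic deprotonation takes the C4 methylene and not the cyclobutane methine C2, and Pd(II) then dehydrosilylates 23 to the C4=C5 enone.

**Step 15**
Reactants: 24 C4=C5 enone
Product: 25 4,5-epoxy C3 ketone (epoxide on the convex face)
Conditions: 30% H2O2, NaOH (cat.), MeOH, 0 °C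
Reagents that add atoms: hydrogen peroxide, OO
Why: Weitz–Scheffer nucleophilic epoxidation: hydroperoxide should add to C5 from the convex face, anti to C9, and the new centres matter only in that C5 now carries oxygen, since C5 is flattened again in step 18.

**Step 16**
Reactants: 25 epoxy ketone
Product: 27 C3=C4 alkene with secondary 5-OH (convex face) and 8-OTBS, via epoxy hydrazone 26 (not isolated)
Conditions: N2H4·H2O, AcOH (cat.), MeOH, 0 °C → rt
Reagents that add atoms: none
Why: Wharton transposition: the hydrazone opens the epoxide, loses N2 and leaves the C3=C4 alkene with the oxygen retained on C5.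

**Step 17**
Reactants: 27 allylic alcohol silyl ether
Product: 28 C5,C8-diol
Conditions: TBAF, THF, rt
Reagents that add atoms: none
Why: Fluoride desilylation of the primary TBS ether, to which alkene and carbinol are inert.

**Step 18**
Reactants: 28 diol
Product: 29 C5 enone (C3=C4) with C8 aldehyde
Conditions: DMP (2.5 equiv), pyridine, CH2Cl2, 0 °C → rt
Reagents that add atoms: none
Why: Double Dess–Martin oxidation gives enone and aldehyde in one operation, and C9, now epimerisable, already has its more stable configuration (formyl on the convex face, trans to C5) and should hold.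

**Step 19**
Reactants: 29 keto aldehyde; 30 methyl propiolate
Product: 31 C8 propargylic alcohols (both C8 epimers) with methyl but-2-ynoate arm C8–C7≡C6–CO2Me
Conditions: 30, LiHMDS, THF, −78 °C; then 29, −78 °C; AcOH quench
Reagents that add atoms: methyl propiolate (30), C#CC(=O)OC
Why: 1,2-Addition of a lithium acetylide: at −78 °C the weakly basic lithium propiolate should add to the aldehyde much faster than to the conjugated α-branched C5 ketone, and the C8 mixture is of no account because this centre is reset in steps 20 and 21.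

**Step 20**
Reactants: 31 propargylic alcohols
Product: 32 C8 ynone
Conditions: DMP, pyridine, CH2Cl2, 0 °C
Reagents that add atoms: none
Why: Dess–Martin oxidation of a propargylic alcohol is mild enough for the electrophilic keto ynoate, which is used at once.

**Step 21**
Reactants: 32 ynone
Product: 33 (8S)-propargylic alcohol
Conditions: (S)-Alpine-Borane (from (−)-α-pinene), THF (concentrated), rt; then HOCH2CH2NH2, Et2O
Reagents that add atoms: none
Why: Midland reduction: hydride passes from the pinanyl group in a boat-like six-membered transition state in which the slim alkynyl group takes the hindered position, so the reagent from (−)-α-pinene should give the 8S carbinol under reagent control, while an ordinary ketone such as the C5 enone reacts far more slowly than an ester-activated ynone.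

**Step 22**
Reactants: 33 (8S)-propargylic alcohol
Product: 34 (8S)-TBS ether ynoate
Conditions: TBSOTf (1.1 equiv), 2,6-lutidine, CH2Cl2, −78 °C
Reagents that add atoms: tert-butyldimethylsilyl triflate, CC(C)(C)[Si](C)(C)OS(=O)(=O)C(F)(F)F
Why: Silylation with a silyl triflate and a hindered pyridine avoids nucleophilic bases that would add to the ynoate, and at −78 °C the alcohol should react before the enone is enolsilylated.

**Step 23**
Reactants: 34 ynoate
Product: 35 (8R)-Z-enoate (C6=C7 cis)
Conditions: H2 (1 atm), Lindlar catalyst, quinoline, EtOAc, rt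
Reagents that add atoms: none
Why: Lindlar semihydrogenation adds H2 syn to give the Z-enoate, which the silyl ether keeps from lactonising; the poisoned catalyst should spare the enone alkene, and the step is placed before sulfur or selenium enters the molecule.

**Step 24**
Reactants: 35 Z-enoate enone
Product: 36 3-phenylselanyl C5 ketone (Se on the convex face) with Z-enoate arm
Conditions: PhSeH (1.0 equiv), Et3N (cat.), CH2Cl2, −20 °C
Reagents that add atoms: benzeneselenol, [SeH]c1ccccc1
Why: Base-catalysed conjugate addition of the selenol is much faster to the cyclohexenone than to the β-substituted enoate; it masks C3=C4 so that in step 25 C5 is a plain, more electrophilic ketone and thiolate cannot be diverted to C3, selenium entering from the convex face anti to C1.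

**Step 25**
Reactants: 36 seleno ketone Z-enoate
Product: 37 tetracyclic aldol (5-OH convex, 6-CO2Me, 7-SPh, 8-OTBS, 3-SePh)
Conditions: PhSH, n-BuLi, THF, −78 °C; then 36, −78 → −20 °C; AcOH quench at −78 °C
Reagents that add atoms: thiophenol, Sc1ccccc1
Why: Thiolate-initiated intramolecular Michael–aldol reaction of an ω-oxo-α,β-unsaturated ester: PhSLi adds to C7 and the ester enolate closes ring D onto C5 (6-exo-trig); the tether C9–C8–C7 can reach only the concave face of the ketone, so C5 receives its OH on the convex face cis to H13, while C6 and C7 (ester and thioether expected equatorial) are erased in step 26.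

**Step 26**
Reactants: 37 tetracyclic aldol
Product: 39 tetracyclic methyl ester 8-TBS ether (C3=C4 and C6=C7 in place), via selenoxide sulfoxide 38 (not isolated)
Conditions: m-CPBA (2.1 equiv), CH2Cl2, −78 °C; then DBU, → rt; then toluene, 60 °C
Reagents that add atoms: none
Why: Chalcogen oxidation followed by two eliminations: the selenoxide undergoes syn-elimination below room temperature with a C4 methylene hydrogen rather than the cyclobutane methine H2 (restores C3=C4), and the β-sulfinyl ester loses sulfenate towards the acidic H6 (syn-elimination or DBU-promoted E1cB) rather than towards H8 (gives C6=C7).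

**Step 27**
Reactants: 39 methyl ester TBS ether
Product: 40 methyl ester of the target (5-OH and 8-OH free)
Conditions: TBAF, THF, 0 °C → rt
Reagents that add atoms: none
Why: Fluoride desilylation spares the acid-sensitive doubly allylic tertiary alcohol, and the freed 8-OH cannot lactonise because the ester lies trans to C8 on C6=C7.

**Step 28**
Reactants: 40 methyl ester
Product: 41 target acid CNP0106718.3
Conditions: LiOH, THF/MeOH/H2O, rt; then 1 M HCl to pH 4, 0 °C
Reagents that add atoms: lithium hydroxide, [Li+].[OH-]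
Why: Saponification of the α,β-unsaturated ester, in which retro-aldol is impossible because C6 is now sp2 and no stereocentre is base-labile.

**Compound list**
1 | (R)-cyclohex-2-en-1-ol | O[C@H]1C=CCCC1 | starting material
2 | (1R,2R,6S)-7-oxabicyclo[4.1.0]heptan-2-ol | O[C@@H]1CCC[C@@H]2O[C@H]12 | intermediate
3 | TBS ether of 2 | CC(C)(C)[Si](C)(C)O[C@@H]1CCC[C@@H]2O[C@H]12 | intermediate
4 | hydroxy selenide (C12–SePh trans to C2–OH) | CC(C)(C)[Si](C)(C)O[C@@H]1CCC[C@@H]([Se]c2ccccc2)[C@@H]1O | intermediate
5 | selenoxide of 4 | CC(C)(C)[Si](C)(C)O[C@@H]1CCC[C@@H]([Se](=O)c2ccccc2)[C@@H]1O | intermediate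
6 | (1S,6R)-6-(tert-butyldimethylsilyloxy)cyclohex-2-en-1-ol | CC(C)(C)[Si](C)(C)O[C@@H]1CCC=C[C@@H]1O | intermediate
7 | triethyl orthoacetate | CCOC(C)(OCC)OCC | starting material
8 | ethyl ketene acetal of 6 | C=C(OCC)O[C@H]1C=CCC[C@H]1O[Si](C)(C)C(C)(C)C | intermediate
9 | ethyl 2-[(1R,4R)-4-(tert-butyldimethylsilyloxy)cyclohex-2-en-1-yl]acetate | CCOC(=O)C[C@@H]1C=C[C@H](O[Si](C)(C)C(C)(C)C)CC1 | intermediate
10 | 2-[(1R,4R)-4-(tert-butyldimethylsilyloxy)cyclohex-2-en-1-yl]acetic acid | OC(=O)C[C@@H]1C=C[C@H](O[Si](C)(C)C(C)(C)C)CC1 | intermediate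
11 | (S)-4-benzyl-1,3-oxazolidin-2-one | O=C1N[C@@H](Cc2ccccc2)CO1 | starting material
12 | pivalic mixed anhydride of 10 | CC(C)(C)C(=O)OC(=O)C[C@@H]1C=C[C@H](O[Si](C)(C)C(C)(C)C)CC1 | intermediate
13 | N-acyl oxazolidinone of 10 | O=C1OC[C@H](Cc2ccccc2)N1C(=O)C[C@@H]3C=C[C@H](O[Si](C)(C)C(C)(C)C)CC3 | intermediate
14 | (E)-undec-2-en-1-ol | CCCCCCCC/C=C/CO | starting material
15 | (E)-1-bromoundec-2-ene | CCCCCCCC/C=C/CBr | intermediate
16 | sodium Z-enolate of 13 | [Na+].[O-]/C(=C\[C@@H]1C=C[C@H](O[Si](C)(C)C(C)(C)C)CC1)N2[C@@H](Cc3ccccc3)COC2=O | intermediate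
17 | (2S,4E)-alkylated imide | O=C1OC[C@H](Cc2ccccc2)N1C(=O)[C@@H](C/C=C/CCCCCCCC)[C@@H]3C=C[C@H](O[Si](C)(C)C(C)(C)C)CC3 | intermediate
18 | (2S,4E)-2-[(1S,4R)-4-(tert-butyldimethylsilyloxy)cyclohex-2-en-1-yl]tridec-4-en-1-ol | OC[C@@H](C/C=C/CCCCCCCC)[C@@H]1C=C[C@H](O[Si](C)(C)C(C)(C)C)CC1 | intermediate
19 | (1R,4S)-4-[(2S,4E)-1-hydroxytridec-4-en-2-yl]cyclohex-2-en-1-ol | OC[C@@H](C/C=C/CCCCCCCC)[C@@H]1C=C[C@H](O)CC1 | intermediate
20 | (1R,4S)-4-[(2S,4E)-1-(tert-butyldimethylsilyloxy)tridec-4-en-2-yl]cyclohex-2-en-1-ol | CC(C)(C)[Si](C)(C)OC[C@@H](C/C=C/CCCCCCCC)[C@@H]1C=C[C@H](O)CC1 | intermediate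
21 | (4S)-4-[(2S,4E)-1-(tert-butyldimethylsilyloxy)tridec-4-en-2-yl]cyclohex-2-en-1-one | O=C1C=C[C@H](CC1)[C@@H](CO[Si](C)(C)C(C)(C)C)C/C=C/CCCCCCCC | intermediate
22 | tricyclic C3 ketone, exo octyl | CCCCCCCC[C@H]1[C@@H]2C(=O)CC[C@@H]3[C@@H](CO[Si](C)(C)C(C)(C)C)C[C@H]1[C@H]23 | intermediate
23 | C3,C4 trimethylsilyl enol ether of 22 | CCCCCCCC[C@H]1[C@@H]2C(O[Si](C)(C)C)=CC[C@@H]3[C@@H](CO[Si](C)(C)C(C)(C)C)C[C@H]1[C@H]23 | intermediate
24 | C3 ketone C4=C5 enone | CCCCCCCC[C@H]1[C@@H]2C(=O)C=C[C@@H]3[C@@H](CO[Si](C)(C)C(C)(C)C)C[C@H]1[C@H]23 | intermediate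
25 | 4,5-epoxy C3 ketone | CCCCCCCC[C@H]1[C@@H]2C(=O)[C@H]4O[C@H]4[C@@H]3[C@@H](CO[Si](C)(C)C(C)(C)C)C[C@H]1[C@H]23 | intermediate
26 | hydrazone of 25 | CCCCCCCC[C@H]1[C@@H]2C(=NN)[C@H]4O[C@H]4[C@@H]3[C@@H](CO[Si](C)(C)C(C)(C)C)C[C@H]1[C@H]23 | intermediate
27 | C3=C4 allylic C5 alcohol, 8-OTBS | CCCCCCCC[C@H]1[C@@H]2C=C[C@@H](O)[C@@H]3[C@@H](CO[Si](C)(C)C(C)(C)C)C[C@H]1[C@H]23 | intermediate
28 | C5,C8-diol | CCCCCCCC[C@H]1[C@@H]2C=C[C@@H](O)[C@@H]3[C@@H](CO)C[C@H]1[C@H]23 | intermediate
29 | C5 enone C8 aldehyde | CCCCCCCC[C@H]1[C@@H]2C=CC(=O)[C@@H]3[C@@H](C=O)C[C@H]1[C@H]23 | intermediate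
30 | methyl propiolate | C#CC(=O)OC | starting material
31 | C8 propargylic alcohols (C8 epimers) | CCCCCCCC[C@H]1[C@@H]2C=CC(=O)[C@@H]3[C@@H](C(O)C#CC(=O)OC)C[C@H]1[C@H]23 | intermediate
32 | C8 ynone | CCCCCCCC[C@H]1[C@@H]2C=CC(=O)[C@@H]3[C@@H](C(=O)C#CC(=O)OC)C[C@H]1[C@H]23 | intermediate
33 | (8S)-propargylic alcohol | CCCCCCCC[C@H]1[C@@H]2C=CC(=O)[C@@H]3[C@@H]([C@H](O)C#CC(=O)OC)C[C@H]1[C@H]23 | intermediate
34 | (8S)-TBS ether ynoate | CCCCCCCC[C@H]1[C@@H]2C=CC(=O)[C@@H]3[C@@H]([C@H](O[Si](C)(C)C(C)(C)C)C#CC(=O)OC)C[C@H]1[C@H]23 | intermediate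
35 | (8R)-Z-enoate | CCCCCCCC[C@H]1[C@@H]2C=CC(=O)[C@@H]3[C@@H]([C@H](O[Si](C)(C)C(C)(C)C)/C=C\C(=O)OC)C[C@H]1[C@H]23 | intermediate
36 | 3-phenylselanyl C5 ketone Z-enoate | CCCCCCCC[C@H]1[C@@H]2[C@@H]([Se]c4ccccc4)CC(=O)[C@@H]3[C@@H]([C@H](O[Si](C)(C)C(C)(C)C)/C=C\C(=O)OC)C[C@H]1[C@H]23 | intermediate
37 | tetracyclic Michael–aldol product | CCCCCCCC[C@H]1[C@@H]2[C@@H]([Se]c5ccccc5)C[C@]3(O)[C@H](C(=O)OC)[C@@H](Sc6ccccc6)[C@@H](O[Si](C)(C)C(C)(C)C)[C@H]4C[C@H]1[C@H]2[C@@H]43 | intermediate
38 | selenoxide sulfoxide of 37 | CCCCCCCC[C@H]1[C@@H]2[C@@H]([Se](=O)c5ccccc5)C[C@]3(O)[C@H](C(=O)OC)[C@@H](S(=O)c6ccccc6)[C@@H](O[Si](C)(C)C(C)(C)C)[C@H]4C[C@H]1[C@H]2[C@@H]43 | intermediate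
39 | tetracyclic methyl ester 8-TBS ether | CCCCCCCC[C@H]1[C@@H]2C=C[C@]3(O)C(C(=O)OC)=C[C@@H](O[Si](C)(C)C(C)(C)C)[C@H]4C[C@H]1[C@H]2[C@@H]43 | intermediate
40 | methyl ester of the target | CCCCCCCC[C@H]1[C@@H]2C=C[C@]3(O)C(C(=O)OC)=C[C@@H](O)[C@H]4C[C@H]1[C@H]2[C@@H]43 | intermediate
41 | CNP0106718.3 | CCCCCCCC[C@H]1[C@@H]2C=C[C@]3(O)C(C(=O)O)=C[C@@H](O)[C@H]4C[C@H]1[C@H]2[C@@H]43 | target

**Step count**
Total step count: 28.
Longest linear sequence: 27 (steps 1–6 and 8–28, from 1).

**Steps most likely to fail**

Step 13.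
- What may go wrong: rotation about C11–C1 and slow spin inversion in the triplet biradical may allow three processes to compete with the wanted coupling. These are closure with octyl endo, reversion with E/Z scrambling of the chain alkene, and intramolecular hydrogen transfer.
- Fallback: the same two bonds are made on a copper(I) template instead of through a triplet enone. It sets out from allylic alcohol 20, whose two alkenes and syn hydroxyl can bind one Cu(I).
- Irradiation at 254 nm with (CuOTf)2·C6H6 in Et2O (Salomon–Kochi photobicyclisation of a 1,6-diene) should give, with the E geometry retained, the tricyclic C3 alcohol F1.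
- Dess–Martin oxidation of this alcohol comes back to the route at 22.

Step 25.
- What may go wrong: proton transfer from the C4 or C13 positions of the ketone to the transient ester enolate, retro-aldol opening of the strained ring D (trans-fused to ring B), and retro-Michael loss of selenolate may all outrun productive closure.
- Fallback: the C6 nucleophile is generated from the alkyne under Lewis-acid conditions and the trigger atom is removed reductively. It sets out from ynoate 34, so steps 23–26 are bypassed.
- MgI2 in CH2Cl2 (0 °C → rt) should add iodide to C7. The magnesium allenolate closes onto the activated C5 carbonyl of the enone from the only face the tether allows, and any iodide taken up at C3 is lost again on work-up. This halo-aldol cyclisation gives the tetracyclic 7-iodo ester F2.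
- Pd(PPh3)4-catalysed hydrodeiodination with Bu3SnH in THF comes back to the route at 39.

Step 16.
- What may go wrong: slow hydrazone formation at the hindered C3 ketone, diimide reduction of the new alkene and cyclisation of the hydrazone onto the epoxide may erode the transposition.
- Fallback: the epoxide is opened by a carbon radical at C3 instead of a diazene. It sets out from 25.
- NaBH4/CeCl3 in MeOH gives the 4,5-epoxy C3 alcohol F3 (either C3 epimer serves).
- 1,1'-Thiocarbonyldiimidazole with DMAP gives the thiocarbonylimidazolide F4.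
- Bu3SnH/AIBN in toluene at 80 °C (Barton–McCombie conditions) generates the C3 radical. This cleaves the C4–O bond and, after hydrogen transfer to the C5 alkoxy radical, comes back to the route at 27.

**Further compounds**
F1 | step 13 | tricyclic C3 alcohol (OH on the concave face) | CCCCCCCC[C@H]1[C@@H]2[C@H](O)CC[C@@H]3[C@@H](CO[Si](C)(C)C(C)(C)C)C[C@H]1[C@H]23
F2 | step 25 | tetracyclic 7-iodo methyl ester 8-TBS ether | CCCCCCCC[C@H]1[C@@H]2C=C[C@]3(O)C(C(=O)OC)=C(I)[C@@H](O[Si](C)(C)C(C)(C)C)[C@H]4C[C@H]1[C@H]2[C@@H]43
F3 | step 16 | 4,5-epoxy C3 alcohol (C3 epimers) | CCCCCCCC[C@H]1[C@@H]2C(O)[C@H]4O[C@H]4[C@@H]3[C@@H](CO[Si](C)(C)C(C)(C)C)C[C@H]1[C@H]23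
F4 | step 16 | C3 thiocarbonylimidazolide of F3 | CCCCCCCC[C@H]1[C@@H]2C(OC(=S)n5ccnc5)[C@H]4O[C@H]4[C@@H]3[C@@H](CO[Si](C)(C)C(C)(C)C)C[C@H]1[C@H]23
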